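The amounts of target in the earlier runs stand highest at the first reading, then fall and level off.

| flask | solid substrate | reagent | remark | time |
|---|---|---|---|---|
| gamma | 0.92 M | 0.45 equiv | run made earlier |  |
| zeta | 0.92 M | 1.8 equiv | run made earlier |  |
| delta | 1.4 M | 0.90 equiv | run made earlier |  |
| flask | 0.92 M | 0.900 equiv |  | 15 h |

- gamma (time / h: target / %): 1.33: 37.3; 3.00: 33.6; 6.00: 30.9; 15.0: 29.7
- zeta (time / h: target / %): 1.33: 85.8; 3.00: 74.5; 6.00: 67.4; 15.0: 65.3
- delta (time / h: target / %): 4.00: 65.7; 8.00: 60.6; 12.0: 60.0; 15.0: 59.6

(standard deviation of a reading: 0.3 percentage points)

- given per volume of solution although it is solid: solid substrate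
- at the start none of the solid substrate is in solution

- cedar: doubling the dissolution coefficient of the solid substrate, all else as stated
- ash: doubling the solubility of the solid substrate, all else as stated
- alder: doubling the amount of reagent, all else as stated

1. amount of target at 15 h, in percent of the solid substrate charged
2. the change that raises the amount of target at 15 h, in percent of the solid substrate charged most ("none" if none brings more than 2 percentage points) (cedar / ash / alder / none)
3. amount of target at 15 h, in percent of the solid substrate charged, after cedar

**What does the end amount follow?** The reagent, I think. The gamma run holds 29.7 % of target at 15.0 h from 0.45 equiv, so f = 66.0 % is the retained share, the target at the end per equivalent of reagent charged, with reagent as the limiting reagent.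

**That is one run at one concentration. Does f survive in delta?** Delta ran at 1.4 M against 0.92 M. With 0.90 equiv, f gives 59.4 %, and delta read 59.6 %, with a scatter of 0.3 percentage points.

**Is the fall over by the asked time?** In the zeta run, the excess over the last reading drops from 9.2 points to 2.1 points between 3.00 h and 6.00 h. That reads as a half-life τ = 1.41 h, much shorter than the run.

**Zeta has 1.8 equiv. Does f promise more than the substrate charged?** It would, so f must count the smaller of reagent and substrate: zeta read 65.3 %, near f itself.

**Your figures?** For the flask, 59.4 %. Alder repeats zeta, a gain of 5.9 points. I expect cedar and ash to leave the end amount where it is, since zeta held 85.8 % as early as 1.33 h, much earlier than the asked time.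

The forecast says 59.5 %, alder, and 59.5 % after cedar, 0.1 points above my flask figure, on the grounds that “the target then relaxes to a fixed share”.

The flask gives 60.0 %, and 60.0 % after cedar; alder gains 5.6 points, cedar 0 points and ash 0 points.

solid substrate ⇌ dissolved substrate, rate k1*(cs1 - [dissolved substrate]) while solid is left; crystals form when [dissolved substrate] > cs1 (solubility = 0.340 M, k = 8.31 /h); dissolved substrate + reagent → target (k = 7.69 /M/h); 2 solid substrate → homo dimer (k = 0.0573 /M/h); target ⇌ isomer of the product (K = 0.500, k = 0.172 /h) In the flask, target and isomer of the product relax by their own step, both ways together, with a half-life of 1.34 h, far shorter than the 15 h of the run, and target goes from 71.1 % at 1.50 h to 60.0 % beside 30.0 % of isomer of the product at 15.0 h, still 60.0 % at 150 h. For a neighbouring flask, like this one but with 0.540 equiv of reagent, f gives 35.6 % of target, and that neighbour holds 36.0 %.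

(Readings and results were computed for substances that don't exist; the scatter is artificial.)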